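**Strategy.** The polyene is cut at C7=C8 and C7'=C8' into crocetindial and two C15 phosphonium salts, each taken from the (R)-p-menthane chiral pool, so both C2 stereocentres are bought. Everything rests on the β-ring: its gem-dimethyl carbon C1 and its polyene-bearing alkene carbon C6 are joined by a biomimetic cation–olefin cyclisation that copies the C50-carotenoid cyclase. Protonating the isopropenyl group beside the preformed C2 stereocentre gives the C1 tertiary cation, which the C5=C6 alkene of an acyclic allylic phosphonium salt traps; one operation gives the ring, its tetrasubstituted alkene and the C7 Wittig handle. The precursor is a ring-opened limonene: a triene phosphonium salt.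

Key step: step 5

Remark: locants C1–C7 and primed locants follow carotenoid numbering (C1 = ring CMe2, C2 = ring stereocentre, C6 = ring carbon bearing the polyene). Commercial (+)-limonene oxide is used as its cis/trans mixture, since both epoxide centres are destroyed in step 1. The Wittig products are equilibrated to the all-E polyenes, as is usual in carotenoid work.

**Step 1**
Reactants: 1 (4R)-limonene 1,2-oxide
Product: 3 (3R)-6-oxo-3-(prop-1-en-2-yl)heptanal, via p-menth-8-ene-1,2-diol 2 (not isolated)
Conditions: H5IO6 (1.2 equiv), THF/H2O, 0 °C → rt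
Reagents that add atoms: water, O
Why: Acidic epoxide hydrolysis followed by periodate glycol cleavage should open the ring to the keto-aldehyde without touching the isopropenyl group or the C4 stereocentre, which becomes C2 of the β-ring.

**Step 2**
Reactants: 3 (3R)-6-oxo-3-(prop-1-en-2-yl)heptanal; 4 ethyl 2-(triphenylphosphoranylidene)propanoate
Product: 5 ethyl (2E,5R)-2-methyl-8-oxo-5-(prop-1-en-2-yl)non-2-enoate
Conditions: 4 (1.05 equiv), CH2Cl2, rt
Reagents that add atoms: ethyl 2-(triphenylphosphoranylidene)propanoate (4), CCOC(=O)C(C)=P(c1ccccc1)(c1ccccc1)c1ccccc1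
Why: A stabilised Wittig ylide should react only with the aldehyde, not the methyl ketone, and give the (E)-trisubstituted enoate, a deactivated and reducible form of the hydroxyprenyl side chain.

**Step 3**
Reactants: 5 ethyl (2E,5R)-2-methyl-8-oxo-5-(prop-1-en-2-yl)non-2-enoate; 6 vinylmagnesium bromide
Product: 7 ethyl (2E,5R)-8-hydroxy-2,8-dimethyl-5-(prop-1-en-2-yl)deca-2,9-dienoate (C8 epimers)
Conditions: CH2=CHMgBr (1.2 equiv), THF, −78 °C; aq. NH4Cl
Reagents that add atoms: vinylmagnesium bromide (6), C=C[Mg]Br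
Why: Grignard 1,2-addition to the ketone should be much faster than attack on the hindered conjugated ester at −78 °C; the new carbinol centre is lost in step 4.

**Step 4**
Reactants: 7 ethyl (2E,5R)-8-hydroxy-2,8-dimethyl-5-(prop-1-en-2-yl)deca-2,9-dienoate; 8 triphenylphosphine
Product: 9 [(6R,8E)-10-ethoxy-3,9-dimethyl-10-oxo-6-(prop-1-en-2-yl)deca-2,8-dien-1-yl]triphenylphosphonium hydrogensulfate (2E/2Z mixture)
Conditions: PPh3 (1.05 equiv), H2SO4 (1.0 equiv), AcOH, 20 °C
Reagents that add atoms: triphenylphosphine (8), c1ccc(cc1)P(c1ccccc1)c1ccccc1; sulfuric acid, OS(=O)(=O)O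
Why: Ionisation of the tertiary allylic alcohol and SN1′ capture of the allyl cation at its primary end by PPh3 is the standard vinyl carbinol → Wittig salt reaction; the medium is only as acidic as Ph3PH+, so the isopropenyl group should stay intact.

**Step 5**
Reactants: 9 [(6R,8E)-10-ethoxy-3,9-dimethyl-10-oxo-6-(prop-1-en-2-yl)deca-2,8-dien-1-yl]triphenylphosphonium hydrogensulfate
Product: 10 {[(5R)-5-[(2E)-4-ethoxy-3-methyl-4-oxobut-2-en-1-yl]-2,6,6-trimethylcyclohex-1-en-1-yl]methyl}triphenylphosphonium hydrogensulfate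
Conditions: conc. H2SO4, AcOH, 0 → 20 °C; ice-water quench, CH2Cl2 extraction
Reagents that add atoms: none
Why: Markovnikov protonation of the 1,1-disubstituted isopropenyl alkene gives the tertiary C1 cation, the trisubstituted C5=C6 alkene attacks it through C6 to form the C1–C6 bond, and the resulting tertiary C5 cation loses a proton, the alkene settling under the equilibrating acid in the tetrasubstituted C5=C6 (β) position. The closest known reactions are the sulfuric acid cyclisations of pseudoionone to β-ionone, of pseudoirones to irones and of geranyl aryl sulfones to β-cyclogeranyl sulfones (Brønsted acid cation–olefin cyclisation). The six-membered ring closes 6-endo-trig through a chair-like transition state with the C2 side chain equatorial. No new stereocentre is formed; the C2 centre comes unchanged from limonene and only has to survive next to the cation. Site selectivity of protonation is secured because the C5=C6 alkene is deactivated by the allylic phosphonium group and the enoate by its protonated ester, so only the isopropenyl group should initiate. Retention at C2 needs ring closure to outrun loss of the C2 proton from the C1 cation, which the pre-folded intramolecular alkene and a short, cold contact time favour.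

**Step 6**
Reactants: 10 the cyclised phosphonium hydrogensulfate; 11 crocetindial, (2E,4E,6E,8E,10E,12E,14E)-2,6,11,15-tetramethylhexadeca-2,4,6,8,10,12,14-heptaenedial
Product: 13 ethyl (2E)-4-[(1R)-2,2,4-trimethyl-3-[(1E,3E,5E,7E,9E,11E,13E,15E)-3,7,12,16-tetramethyl-17-oxoheptadeca-1,3,5,7,9,11,13,15-octaen-1-yl]cyclohex-3-en-1-yl]-2-methylbut-2-enoate, via phosphorus ylide 12 (not isolated)
Conditions: 11 (3 equiv), NaOEt (2.1 equiv), EtOH/CH2Cl2, 0 °C → rt; then heptane, reflux (E/Z equilibration)
Reagents that add atoms: crocetindial (11), O=C/C(C)=C/C=C/C(C)=C/C=C/C=C(C)/C=C/C=C(C)/C=O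
Why: Wittig olefination of the non-enolisable dialdehyde with the cyclogeranyl-type ylide (C15 + C20 carotenoid logic) should form C7=C8; excess dialdehyde favours mono-olefination, and the hindered 7Z isomer should equilibrate thermally to 7E.

**Step 7**
Reactants: 14 (R)-(+)-α-terpineol
Product: 16 4-[(3R)-5-hydroxy-2,2-dimethyloxolan-3-yl]butan-2-one (anomers), via secondary ozonide 15 (not isolated)
Conditions: O3, CH2Cl2, −78 °C; then Me2S, −78 °C → rt
Reagents that add atoms: ozone, [O-][O+]=O
Why: Ozonolysis of the only alkene should give the keto-aldehyde, whose aldehyde is trapped by the tertiary alcohol as a five-membered lactol; the stereocentre (later C2') is untouched.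

**Step 8**
Reactants: 16 4-[(3R)-5-hydroxy-2,2-dimethyloxolan-3-yl]butan-2-one; 17 isopropyltriphenylphosphonium iodide
Product: 19 (5R)-5-(2-hydroxypropan-2-yl)-8-methylnon-7-en-2-one, via isopropylidenetriphenylphosphorane 18 (not isolated)
Conditions: 17 (2.3 equiv), n-BuLi (2.2 equiv), THF, 0 °C; then 16, −78 → 0 °C
Reagents that add atoms: isopropyltriphenylphosphonium iodide (17), CC(C)[P+](c1ccccc1)(c1ccccc1)c1ccccc1.[I-]
Why: Lactol Wittig olefination: the lactolate opens to the aldehyde, which the disubstituted ylide should olefinate far faster than the methyl ketone (a tetrasubstituted alkene would have to form there), installing the prenyl group and freeing the tertiary alcohol.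

**Step 9**
Reactants: 19 (5R)-5-(2-hydroxypropan-2-yl)-8-methylnon-7-en-2-one
Product: 20 (3E,5S)-5-(2-hydroxypropan-2-yl)-8-methylnona-3,7-dien-2-one
Conditions: IBX (1.5 equiv), 4-methoxypyridine N-oxide (1.5 equiv), DMSO, 25 °C
Reagents that add atoms: none
Why: IBX α,β-dehydrogenation of a ketone can only desaturate the CH2–CH2 side of a methyl ketone, so it should give the (E)-enone that becomes C3'=C4'; the neutral room-temperature conditions spare the γ stereocentre.

**Step 10**
Reactants: 20 (3E,5S)-5-(2-hydroxypropan-2-yl)-8-methylnona-3,7-dien-2-one; 6 vinylmagnesium bromide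
Product: 21 (4E,6S)-6-(2-hydroxypropan-2-yl)-3,9-dimethyldeca-1,4,8-trien-3-ol (C3 epimers)
Conditions: CH2=CHMgBr (2.5 equiv), THF, −78 °C; aq. NH4Cl
Reagents that add atoms: vinylmagnesium bromide (6), C=C[Mg]Br
Why: Vinyl Grignard reagents add 1,2 to enones (as in the ionone → vinyl-ionol conversion); one equivalent is spent on the free hydroxyl and the new carbinol centre is lost in step 11.

**Step 11**
Reactants: 21 (4E,6S)-6-(2-hydroxypropan-2-yl)-3,9-dimethyldeca-1,4,8-trien-3-ol; 22 triphenylphosphine hydrobromide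
Product: 23 [(2E,4E,6S)-6-(2-hydroxypropan-2-yl)-3,9-dimethyldeca-2,4,8-trien-1-yl]triphenylphosphonium bromide
Conditions: PPh3·HBr (1.05 equiv), MeOH, 0 °C → rt; crystallisation of the 2E isomer
Reagents that add atoms: triphenylphosphine hydrobromide (22), [Br-].c1ccc(cc1)[PH+](c1ccccc1)c1ccccc1
Why: Only the bis-allylic tertiary alcohol ionises under this mild acid; the pentadienyl cation is captured by PPh3 at its primary terminus (vinyl carbinol → Wittig salt reaction), while the saturated tertiary alcohol and the prenyl group should be left alone.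

**Step 12**
Reactants: 13 the C35 aldehyde ester; 23 the dienyl phosphonium bromide
Product: 25 all-E C50 ethyl ester (the target with CO2Et in place of CH2OH), via phosphorus ylide 24 (not isolated)
Conditions: 23 (1.5 equiv), NaOEt (1.6 equiv), EtOH/CH2Cl2, 0 °C → rt; then cat. I2, hexane/CH2Cl2, daylight (E/Z equilibration)
Reagents that add atoms: the dienyl phosphonium bromide (23), CC(C)=CC[C@@H](/C=C/C(C)=C/C[P+](c1ccccc1)(c1ccccc1)c1ccccc1)C(C)(C)O.[Br-]
Why: Wittig olefination of the polyenal with the allylic ylide should form C7'=C8'; the free tertiary hydroxyl is tolerated and iodine-catalysed equilibration should give the all-E chromophore without touching either sp3 stereocentre.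

**Step 13**
Reactants: 25 all-E C50 ethyl ester
Product: 26 target, (2R,2'S)-2-[(2E)-4-hydroxy-3-methylbut-2-enyl]-2'-(3-methylbut-2-enyl)-3',4'-didehydro-1',2'-dihydro-β,ψ-caroten-1'-ol
Conditions: DIBAL-H (4 equiv), CH2Cl2, −78 → −40 °C; Rochelle salt work-up
Reagents that add atoms: none
Why: DIBAL 1,2-reduction of the conjugated ester should give the (E)-allylic primary alcohol and leave the polyene and the tertiary alcohol unchanged.

**Compound list**

1 | (4R)-limonene 1,2-oxide (cis/trans mixture) | CC(=C)[C@@H]1CCC2(C)OC2C1 | starting material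
2 | (4R)-1-methyl-4-(prop-1-en-2-yl)cyclohexane-1,2-diol | CC(=C)[C@@H]1CCC(C)(O)C(O)C1 | intermediate
3 | (3R)-6-oxo-3-(prop-1-en-2-yl)heptanal | CC(=O)CC[C@H](CC=O)C(C)=C | intermediate
4 | ethyl 2-(triphenylphosphoranylidene)propanoate | CCOC(=O)C(C)=P(c1ccccc1)(c1ccccc1)c1ccccc1 | starting material
5 | ethyl (2E,5R)-2-methyl-8-oxo-5-(prop-1-en-2-yl)non-2-enoate | CC(=O)CC[C@H](C/C=C(\C)C(=O)OCC)C(C)=C | intermediate
6 | vinylmagnesium bromide | C=C[Mg]Br | starting material
7 | ethyl (2E,5R)-8-hydroxy-2,8-dimethyl-5-(prop-1-en-2-yl)deca-2,9-dienoate | C=CC(C)(O)CC[C@H](C/C=C(\C)C(=O)OCC)C(C)=C | intermediate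
8 | triphenylphosphine | c1ccc(cc1)P(c1ccccc1)c1ccccc1 | starting material
9 | [(6R,8E)-10-ethoxy-3,9-dimethyl-10-oxo-6-(prop-1-en-2-yl)deca-2,8-dien-1-yl]triphenylphosphonium hydrogensulfate | c1ccc(cc1)[P+](c1ccccc1)(c1ccccc1)CC=C(C)CC[C@H](C/C=C(\C)C(=O)OCC)C(C)=C.OS(=O)(=O)[O-] | intermediate
10 | {[(5R)-5-[(2E)-4-ethoxy-3-methyl-4-oxobut-2-en-1-yl]-2,6,6-trimethylcyclohex-1-en-1-yl]methyl}triphenylphosphonium hydrogensulfate | c1ccc(cc1)[P+](c1ccccc1)(c1ccccc1)CC2=C(C)CC[C@H](C/C=C(\C)C(=O)OCC)C2(C)C.OS(=O)(=O)[O-] | intermediate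
11 | crocetindial | O=C/C(C)=C/C=C/C(C)=C/C=C/C=C(C)/C=C/C=C(C)/C=O | starting material
12 | ylide of 10 | c1ccc(cc1)P(c1ccccc1)(c1ccccc1)=CC2=C(C)CC[C@H](C/C=C(\C)C(=O)OCC)C2(C)C | intermediate
13 | C35 aldehyde ester | O=C/C(C)=C/C=C/C(C)=C/C=C/C=C(C)/C=C/C=C(C)/C=C/C1=C(C)CC[C@H](C/C=C(\C)C(=O)OCC)C1(C)C | intermediate
14 | (R)-(+)-α-terpineol | CC1=CC[C@@H](CC1)C(C)(C)O | starting material
15 | secondary ozonide of 14 | CC12CC[C@H](CC(OO1)O2)C(C)(C)O | intermediate
16 | 4-[(3R)-5-hydroxy-2,2-dimethyloxolan-3-yl]butan-2-one | CC(=O)CC[C@@H]1CC(O)OC1(C)C | intermediate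
17 | isopropyltriphenylphosphonium iodide | CC(C)[P+](c1ccccc1)(c1ccccc1)c1ccccc1.[I-] | starting material
18 | isopropylidenetriphenylphosphorane | CC(C)=P(c1ccccc1)(c1ccccc1)c1ccccc1 | intermediate
19 | (5R)-5-(2-hydroxypropan-2-yl)-8-methylnon-7-en-2-one | CC(=O)CC[C@H](CC=C(C)C)C(C)(C)O | intermediate
20 | (3E,5S)-5-(2-hydroxypropan-2-yl)-8-methylnona-3,7-dien-2-one | CC(=O)/C=C/[C@H](CC=C(C)C)C(C)(C)O | intermediate
21 | (4E,6S)-6-(2-hydroxypropan-2-yl)-3,9-dimethyldeca-1,4,8-trien-3-ol | C=CC(C)(O)/C=C/[C@H](CC=C(C)C)C(C)(C)O | intermediate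
22 | triphenylphosphine hydrobromide | [Br-].c1ccc(cc1)[PH+](c1ccccc1)c1ccccc1 | starting material
23 | [(2E,4E,6S)-6-(2-hydroxypropan-2-yl)-3,9-dimethyldeca-2,4,8-trien-1-yl]triphenylphosphonium bromide | CC(C)=CC[C@@H](/C=C/C(C)=C/C[P+](c1ccccc1)(c1ccccc1)c1ccccc1)C(C)(C)O.[Br-] | intermediate
24 | ylide of 23 | CC(C)=CC[C@@H](/C=C/C(C)=C/C=P(c1ccccc1)(c1ccccc1)c1ccccc1)C(C)(C)O | intermediate
25 | all-E C50 ethyl ester | CC(C)=CC[C@@H](/C=C/C(C)=C/C=C/C(C)=C/C=C/C(C)=C/C=C/C=C(C)/C=C/C=C(C)/C=C/C1=C(C)CC[C@H](C/C=C(\C)C(=O)OCC)C1(C)C)C(C)(C)O | intermediate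
26 | CNP0286110.1 | CC(C)=CC[C@@H](/C=C/C(C)=C/C=C/C(C)=C/C=C/C(C)=C/C=C/C=C(C)/C=C/C=C(C)/C=C/C1=C(C)CC[C@H](C/C=C(\C)CO)C1(C)C)C(C)(C)O | target

**Count.** Total: 13 steps. Longest linear sequence: 8 steps (steps 1–6, 12, 13).

**Steps most likely to fail**

1. Step 5. The C1 cation may lose the C2 proton (or take a 1,2-hydride shift from C2) before the phosphonium-deactivated alkene closes the ring, which would erode the configuration at C2; the alkene may also fail to settle fully in the β position. Fallback: cyclise a neutral acetate instead and make the phosphonium salt afterwards. From 7, acetylation (Ac2O, DMAP, Et3N) should give the tertiary allylic acetate F1. A PdCl2(MeCN)2-catalysed 1,3-acetoxy shift should give the primary allylic acetate F2. Acid cyclisation of this geranyl-acetate analogue (H2SO4/AcOH, alkene equilibrated to the β position) should give the β-cyclogeranyl-type acetate F3. PPh3/H2SO4 in AcOH (allylic acetate → phosphonium salt, as practised on retinyl acetate) returns to 10.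

2. Step 9. The IBX dehydrogenation may stall, or go on through the γ-position toward a cross-conjugated dienone, which would destroy the stereocentre. Fallback: Saegusa–Ito oxidation. From 19, TMSCl/NaI/Et3N in MeCN (thermodynamic conditions) should give the internal silyl enol ether with the tertiary alcohol also silylated, F4. Pd(OAc)2 in MeCN should give the (E)-enone silyl ether F5, and K2CO3/MeOH returns to 20.

3. Step 8. Lactol opening may be slow relative to enolisation or olefination of the methyl ketone, so that ylide is consumed unproductively. Fallback: olefinate the free aldehyde of the limonene series and hydrate afterwards. From 3, one equivalent of ylide 18 at −78 °C should give the isopropenyl prenyl ketone F6. Oxymercuration with Hg(OAc)2 in THF/H2O (1,1-disubstituted alkenes react much faster than trisubstituted ones) and NaBH4 demercuration, which also reduces the ketone, should give the diol F7. Dess–Martin oxidation of the secondary alcohol returns to 19.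

**Further compounds**

F1 | step 5 | ethyl (2E,5R)-8-acetoxy-2,8-dimethyl-5-(prop-1-en-2-yl)deca-2,9-dienoate | C=CC(C)(OC(C)=O)CC[C@H](C/C=C(\C)C(=O)OCC)C(C)=C
F2 | step 5 | ethyl (2E,5R)-10-acetoxy-2,8-dimethyl-5-(prop-1-en-2-yl)deca-2,8-dienoate | CC(=O)OCC=C(C)CC[C@H](C/C=C(\C)C(=O)OCC)C(C)=C
F3 | step 5 | ethyl (2E)-4-[(1R)-3-(acetoxymethyl)-2,2,4-trimethylcyclohex-3-en-1-yl]-2-methylbut-2-enoate | CC(=O)OCC1=C(C)CC[C@H](C/C=C(\C)C(=O)OCC)C1(C)C
F4 | step 9 | (5S)-8-methyl-2-(trimethylsilyloxy)-5-[2-(trimethylsilyloxy)propan-2-yl]nona-2,7-diene | CC(O[Si](C)(C)C)=CC[C@H](CC=C(C)C)C(C)(C)O[Si](C)(C)C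
F5 | step 9 | (3E,5S)-8-methyl-5-[2-(trimethylsilyloxy)propan-2-yl]nona-3,7-dien-2-one | CC(=O)/C=C/[C@H](CC=C(C)C)C(C)(C)O[Si](C)(C)C
F6 | step 8 | (5R)-8-methyl-5-(prop-1-en-2-yl)non-7-en-2-one | CC(=O)CC[C@H](CC=C(C)C)C(C)=C
F7 | step 8 | (5R)-5-(2-hydroxypropan-2-yl)-8-methylnon-7-en-2-ol | CC(O)CC[C@H](CC=C(C)C)C(C)(C)O
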